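Readings and results come from a simulation with made-up constants; scatter was added.

**The product.** E is the product I want: L with two ligands exchanged for G, each exchange setting one X free.

the same everywhere: L 0.10 M

| charge | G | X | remark | time |
|---|---|---|---|---|
| dusk | 0.11 M | 0.50 M | run made earlier |  |
| spring | 0.24 M | 0.50 M | run made earlier |  |
| amber | 0.200 M | 0.500 M |  | 12 min |
| red | 0.0800 M | 0.500 M |  | 12 min |

| run | time / min | E / % | Q / % | L / % |
|---|---|---|---|---|
| dusk | 0.667 | 7 | 4 | 39 |
| dusk | 1.33 | 14 | 2 | 30 |
| dusk | 2.50 | 19 | 2 | 23 |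
| dusk | 4.00 | 18 | 5 | 26 |
| dusk | 8.00 | 17 | 0 | 31 |
| spring | 1.50 | 30 | 12 | 6 |
| spring | 3.00 | 42 | 10 | 2 |
| spring | 5.00 | 43 | 13 | 2 |
| spring | 6.00 | 41 | 10 | 4 |
| spring | 8.00 | 33 | 7 | 2 |

(standard deviation of a reading: 1.5 percentage points)

* which of these holds the largest part of the L at the end of amber (D / L / J / E / Q)
* which of these holds the largest part of the L at the end of red (D / L / J / E / Q)
* how much E is there at the end of amber, in percent of the L charged



**Main step.** Taking exchange first, I count the equivalents, G per L charged: 1.10 in dusk, 2.40 in spring, 2.00 in amber, 0.800 in red. Spring, the nearest to amber, reads E at 43 % at 5.00 min, more than its L or Q. But J and D go unread: 42.0 % of spring's L is unaccounted for at 5.00 min, about E's size, and spring differs from amber in charge and time. So J stays a rival, and E ahead in amber is my lean, not something the readings show.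

**One drain.** The late readings add a process: spring's E falls to 33 % by 8.00 min, a read rate of 0.0882 min⁻¹. Carried on to 12 min, that reading leaves 23.2 % of E, my number for amber.

**Late end.** Dusk's L climbs from 23 % to 31 % meanwhile, so L comes back. I assume the drain leaves from E and keeps its two G. Then the L that finally stays unexchanged is one minus half the equivalents, and I call this the bare end: 45.0 % for dusk and 60.0 % for red. G is the limiting reagent in red. The bare end is a late limit and tells me nothing of J at 12 min, so L ahead of J in red is my lean, no more.

**The forecast.** It names J for amber, J for red and 26 % of E in amber, range 20 % to 33 %, on “a slow drain from Q to D”. We part on both leaders, and my E is lower.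

**The flask.** Amber gives 26.0 % of E, and E leads there, ahead of J at 11.9 %.

    L + G ⇌ X + J (K = 110, k = 0.407 M⁻¹ s⁻¹)
    J + G ⇌ X + E (K = 310, k = 0.114 M⁻¹ s⁻¹)
    E + G ⇌ X + Q (K = 4.00, k = 0.635 M⁻¹ s⁻¹)
    Q + G ⇌ X + D (K = 5.80, k = 0.905 M⁻¹ s⁻¹)
    E → Z (k = 0.00232 s⁻¹)

**Bare end, again.** Red's leader is L at 45.6 %. Left to 120 min, red's L stands at 56.8 % against its bare end of 60.0 %. Amber's charge with 0.40 M of L has 0.500 equivalents and a bare end of 75.0 %, and its L stands below that at 62.0 %.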